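**Retrosynthetic overview**
1. The last skeletal bond is the depside ester O4(ring B)–C(=O)(ring A). Cutting it gives the ring B phenol methyl 2,4-dihydroxy-3,5,6-trimethylbenzoate and a 2′,4′-di-O-benzyl-3′-formyl ring A acid chloride; hydrogenolysis of the two benzyl ethers ends the route.
2. Feature used: in ring B, C3–C4–C5 with the methyl groups on C3 and C5 is the carbon chain of pentan-3-one, and C6(CH3)–C1(CO2CH3)–C2(O) is an acetylmalonate. All six ring carbons therefore arrive already substituted, and the symmetric ketone allows no regioisomer.
3. Ring B is the only ring that is built. An anionic (3+3) annulation closes it: C5–C6 by addition–elimination on dimethyl 2-(1-chloroethylidene)malonate, C2–C3 by Claisen closure of the derived dianion, then tautomerisation to the arene.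
4. Ring A comes from 4,5-dimethylresorcinol: formyl at C1′ (later oxidised to CO2H), bromine at C3′ (later exchanged for CHO), benzyl on both oxygens.
5. Order: chloroalkylidene malonate (steps 1–2), ring B (step 3), ring A acid chloride (steps 4–9), union and deprotection (steps 10–11).

Key step: step 3

Assumption: 4,5-dimethylbenzene-1,3-diol is taken to be a catalogue compound; the other starting materials are bulk chemicals.

**Step 1**
Reactants: 1 dimethyl malonate; 2 acetyl chloride
Product: 3 dimethyl 2-acetylmalonate (largely enolised)
Conditions: MgCl2 (1.0 equiv), Et3N (2.0 equiv), MeCN, 0 °C; 2 (1.0 equiv), 0 °C → rt; aq HCl work-up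
Reagents that add atoms: none
Why: C-acylation of a malonate under soft enolisation, in which MgCl2 chelates the diester so that Et3N suffices as base and the magnesium chelate of the more acidic tricarbonyl product prevents a second acylation.

**Step 2**
Reactants: 3 dimethyl 2-acetylmalonate
Product: 4 dimethyl 2-(1-chloroethylidene)malonate
Conditions: POCl3 (excess), n-Bu3N (1.0 equiv), 110 °C; ice-water work-up
Reagents that add atoms: phosphoryl chloride, O=P(Cl)(Cl)Cl
Why: The enol is O-phosphorylated and chloride then displaces dichlorophosphate by addition–elimination at the doubly activated carbon, the standard conversion of acylmalonates into beta-chloroalkylidene malonates, and no alkene geometry arises because C1 carries two like esters.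

**Step 3**
Reactants: 5 pentan-3-one; 4 dimethyl 2-(1-chloroethylidene)malonate
Product: 9 methyl 2,4-dihydroxy-3,5,6-trimethylbenzoate, via lithium enolate 6 (not isolated), via alkylidenemalonate adduct 7 (not isolated), via dilithium dianion 8 (not isolated)
Conditions: 5 (2.1 equiv), LiN(iPr)2 (2.1 equiv), THF, −78 °C; 4 (1.0 equiv), −78 °C; LiN(iPr)2 (2.3 equiv), −78 °C → rt; 1 M HCl
Reagents that add atoms: none
Why: Proposed new method: Enolate 6 adds to the chlorine-bearing carbon of 4 and the malonate anion formed expels chloride (bond C5–C6); the CH of 7 that is alpha to the ketone and vinylogous to the malonate is so acidic that it quenches a second enolate at once, which is why two equivalents of 6 are charged and no free amide base meets 4. The second charge of LiN(iPr)2 re-enolises the released ketone and takes a proton from the ethyl CH2 of the monoanion, in the manner of 1,3-dicarbonyl dianion formation, to give 8. On warming, the terminal carbon C3 of 8 attacks an ester carbonyl (C2) in a 6-(enolendo)-exo-trig Claisen closure of ring B; the C5–C6 bond of the delocalised anion has only partial double-bond character and can turn C4 cis to C1, and because C1 carries two esters one of them is then always in reach. Loss of methoxide and two enolisations aromatise the ring, so the one stereocentre that appears on the way (C5 of 7, racemic) is erased and nothing stereochemical has to be controlled. The closest known reaction types are the addition–elimination of ketone enolates to beta-alkoxy- or beta-halo-alkylidene malonates, the terminal C-acylation of 1,3-dicarbonyl dianions and the Michael–Claisen synthesis of dihydroresorcylates from malonates and enones; their union on a fully substituted ring is what is new. The selectivity needed is C- over O-acylation: closure through the ketone oxygen gives an enol lactone that the lithium methoxide set free can reopen, whereas C-acylation is made irreversible by aromatisation, and the symmetry of 5 removes any choice of regiochemistry.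

**Step 4**
Reactants: 10 4,5-dimethylbenzene-1,3-diol (4,5-dimethylresorcinol)
Product: 12 2,4-dihydroxy-5,6-dimethylbenzaldehyde, via aryl iminium chloride 11 (not isolated)
Conditions: POCl3 (1.2 equiv), DMF, 0 °C → rt; H2O, 50 °C
Reagents that add atoms: N,N-dimethylformamide, CN(C)C=O; water, O
Why: Vilsmeier–Haack formylation, in which the chloroiminium ion attacks C6 of the resorcinol (para to one hydroxyl, ortho to the other) rather than the crowded C2 between the two hydroxyls, as orcinol does, and water then hydrolyses 11.

**Step 5**
Reactants: 12 2,4-dihydroxy-5,6-dimethylbenzaldehyde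
Product: 13 3-bromo-2,4-dihydroxy-5,6-dimethylbenzaldehyde
Conditions: NBS (1.0 equiv), MeCN, 0 °C, dark
Reagents that add atoms: N-bromosuccinimide, O=C1CCC(=O)N1Br
Why: Electrophilic aromatic bromination at C3, the only ring C–H left and activated by both flanking hydroxyls, while polar and dark conditions keep the reagent away from the benzylic methyl groups.

**Step 6**
Reactants: 13 3-bromo-2,4-dihydroxy-5,6-dimethylbenzaldehyde
Product: 14 2,4-bis(benzyloxy)-3-bromo-5,6-dimethylbenzaldehyde
Conditions: BnBr (2.4 equiv), K2CO3 (3 equiv), DMF, 60 °C
Reagents that add atoms: benzyl bromide, BrCc1ccccc1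
Why: Double Williamson ether synthesis, with enough heat in DMF to alkylate also the 2-hydroxyl that is hydrogen-bonded to the aldehyde.

**Step 7**
Reactants: 14 2,4-bis(benzyloxy)-3-bromo-5,6-dimethylbenzaldehyde
Product: 15 2,4-bis(benzyloxy)-3-bromo-5,6-dimethylbenzoic acid
Conditions: NaClO2, NaH2PO4, 2-methylbut-2-ene, t-BuOH/THF/H2O, rt
Reagents that add atoms: sodium chlorite, [Na+].[O-]Cl=O
Why: Pinnick oxidation, which converts the aldehyde without touching benzyl ethers or aryl bromide, the alkene trapping hypochlorous acid and the fully substituted ring offering no site for chlorination.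

**Step 8**
Reactants: 15 2,4-bis(benzyloxy)-3-bromo-5,6-dimethylbenzoic acid
Product: 17 2,4-bis(benzyloxy)-3-formyl-5,6-dimethylbenzoic acid, via dilithiated benzoate 16 (not isolated)
Conditions: n-BuLi (2.2 equiv), THF, −78 °C; DMF (5 equiv), −78 → 0 °C; 1 M HCl
Reagents that add atoms: N,N-dimethylformamide, CN(C)C=O
Why: Bromine–lithium exchange followed by formylation with DMF, in which the first equivalent of n-BuLi makes the hindered and inert carboxylate, the second exchanges bromine faster than any deprotonation at −78 °C to give an aryllithium held between two ether oxygens, and acid work-up releases the aldehyde.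

**Step 9**
Reactants: 17 2,4-bis(benzyloxy)-3-formyl-5,6-dimethylbenzoic acid
Product: 18 2,4-bis(benzyloxy)-3-formyl-5,6-dimethylbenzoyl chloride
Conditions: (COCl)2 (1.5 equiv), DMF (cat.), CH2Cl2, 0 °C → rt; evaporation, used crude
Reagents that add atoms: oxalyl chloride, O=C(Cl)C(=O)Cl
Why: Acid chloride formation with oxalyl chloride under DMF catalysis, mild enough for the aryl aldehyde and the benzyl ethers.

**Step 10**
Reactants: 9 methyl 2,4-dihydroxy-3,5,6-trimethylbenzoate; 18 2,4-bis(benzyloxy)-3-formyl-5,6-dimethylbenzoyl chloride
Product: 20 methyl 4-{[2,4-bis(benzyloxy)-3-formyl-5,6-dimethylbenzoyl]oxy}-2-hydroxy-3,5,6-trimethylbenzoate, via sodium phenoxide 19 (not isolated)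
Conditions: 9, NaH (1.0 equiv), THF, 0 °C; 18 (1.05 equiv), 0 → 40 °C
Reagents that add atoms: none
Why: Acylation of a phenoxide by an acid chloride, in which one equivalent of NaH ionises only the more acidic 4-hydroxyl para to the ester while the 2-hydroxyl stays locked in its hydrogen bond to the ester carbonyl, so the depside bond should form at O4 alone.

**Step 11**
Reactants: 20 methyl 4-{[2,4-bis(benzyloxy)-3-formyl-5,6-dimethylbenzoyl]oxy}-2-hydroxy-3,5,6-trimethylbenzoate
Product: 21 pseudocyphellarin A, methyl 4-[(3-formyl-2,4-dihydroxy-5,6-dimethylbenzoyl)oxy]-2-hydroxy-3,5,6-trimethylbenzoate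
Conditions: H2 (1 atm), 10% Pd/C, EtOAc, rt, stopped after uptake of two equivalents of H2
Reagents that add atoms: none
Why: Catalytic hydrogenolysis of two benzyl aryl ethers, in which the aldehyde, flanked by two oxygens and hydrogen-bonded as soon as they are free, should be reduced far more slowly, and the aprotic solvent spares the depside ester from alcoholysis.

**Compound list**
1 | dimethyl malonate | COC(=O)CC(=O)OC | starting material
2 | acetyl chloride | CC(Cl)=O | starting material
3 | dimethyl 2-acetylmalonate | CC(=O)C(C(=O)OC)C(=O)OC | intermediate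
4 | dimethyl 2-(1-chloroethylidene)malonate | COC(=O)C(=C(C)Cl)C(=O)OC | intermediate
5 | pentan-3-one | CCC(=O)CC | starting material
6 | lithium pent-2-en-3-olate (enolate geometry without consequence) | [Li+].CC=C([O-])CC | intermediate
7 | dimethyl 2-(3-methyl-4-oxohexan-2-ylidene)malonate (racemic, held in the flask as its lithium salt) | CCC(=O)C(C)C(C)=C(C(=O)OC)C(=O)OC | intermediate
8 | dilithium dianion of 7 (ketone enolate plus vinylogous malonate anion, geometry mobile) | [Li+].[Li+].CC=C([O-])C(C)=C(C)[C-](C(=O)OC)C(=O)OC | intermediate
9 | methyl 2,4-dihydroxy-3,5,6-trimethylbenzoate | COC(=O)c1c(C)c(C)c(O)c(C)c1O | intermediate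
10 | 4,5-dimethylbenzene-1,3-diol | Cc1c(C)cc(O)cc1O | starting material
11 | N-(2,4-dihydroxy-5,6-dimethylbenzylidene)-N-methylmethanaminium chloride | C[N+](C)=Cc1c(C)c(C)c(O)cc1O.[Cl-] | intermediate
12 | 2,4-dihydroxy-5,6-dimethylbenzaldehyde | O=Cc1c(C)c(C)c(O)cc1O | intermediate
13 | 3-bromo-2,4-dihydroxy-5,6-dimethylbenzaldehyde | O=Cc1c(C)c(C)c(O)c(Br)c1O | intermediate
14 | 2,4-bis(benzyloxy)-3-bromo-5,6-dimethylbenzaldehyde | O=Cc1c(C)c(C)c(OCc2ccccc2)c(Br)c1OCc1ccccc1 | intermediate
15 | 2,4-bis(benzyloxy)-3-bromo-5,6-dimethylbenzoic acid | OC(=O)c1c(C)c(C)c(OCc2ccccc2)c(Br)c1OCc1ccccc1 | intermediate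
16 | lithium 2,4-bis(benzyloxy)-3-lithio-5,6-dimethylbenzoate | [Li+].[O-]C(=O)c1c(C)c(C)c(OCc2ccccc2)c([Li])c1OCc1ccccc1 | intermediate
17 | 2,4-bis(benzyloxy)-3-formyl-5,6-dimethylbenzoic acid | OC(=O)c1c(C)c(C)c(OCc2ccccc2)c(C=O)c1OCc1ccccc1 | intermediate
18 | 2,4-bis(benzyloxy)-3-formyl-5,6-dimethylbenzoyl chloride | ClC(=O)c1c(C)c(C)c(OCc2ccccc2)c(C=O)c1OCc1ccccc1 | intermediate
19 | sodium 3-hydroxy-4-(methoxycarbonyl)-2,5,6-trimethylphenolate | [Na+].COC(=O)c1c(C)c(C)c([O-])c(C)c1O | intermediate
20 | methyl 4-{[2,4-bis(benzyloxy)-3-formyl-5,6-dimethylbenzoyl]oxy}-2-hydroxy-3,5,6-trimethylbenzoate | COC(=O)c1c(C)c(C)c(OC(=O)c2c(C)c(C)c(OCc3ccccc3)c(C=O)c2OCc2ccccc2)c(C)c1O | intermediate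
21 | pseudocyphellarin A (achiral) | COC(=O)c1c(C)c(C)c(OC(=O)c2c(C)c(C)c(O)c(C=O)c2O)c(C)c1O | target

**Total step count:** 11.
**Longest linear sequence:** 8 (steps 4–11, from 4,5-dimethylbenzene-1,3-diol). The ring B branch contributes steps 1–3.

**Steps most likely to fail**

1. **Step 3.**
 - Risk: the ester that must be attacked belongs to a malonate anion and is a weak electrophile, so closure may stall. Acylation through oxygen or simple reprotonation on work-up could then prevail. In the first stage the enolate may also act as a base on the allylic methyl group of 4 instead of adding to the fully substituted carbon.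
 - Fallback (known chemistry, one oxidation level lower; sets out from 5 and 1, returns at 9): pentan-3-one 5 is condensed with acetaldehyde under acid catalysis to (E)-4-methylhex-4-en-3-one F1. NaOMe in refluxing methanol adds dimethyl malonate 1 to F1 to give dimethyl 2-(3-methyl-4-oxohexan-2-yl)malonate F2. This closes in the same pot, through the ethyl CH2 onto an ester that is reversibly protonated and therefore electrophilic, to methyl 3,5,6-trimethyl-2,4-dioxocyclohexane-1-carboxylate F3. Dehydrogenation of F3 with DDQ in refluxing dioxane then gives 9.

2. **Step 10.**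
 - Risk: acyl transfer between two di-ortho-substituted partners may be slow. That leaves time for hydrolysis of the acid chloride or for acylation at the chelated 2-hydroxyl.
 - Fallback (dissociative activation instead of addition–elimination; sets out from 17 and 9, returns at 20): acid 17 is treated with trifluoroacetic anhydride in toluene to give 2,4-bis(benzyloxy)-3-formyl-5,6-dimethylbenzoic trifluoroacetic anhydride F4. This ionises to an acylium ion stabilised by the 2′- and 4′-oxygens. The linear electrophile is taken up by the free 4-hydroxyl of 9 without base, so the hydrogen-bonded 2-hydroxyl is never ionised.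

3. **Step 8.**
 - Risk: proton transfer to the aryllithium from a benzylic OCH2 or from the C6′ methyl group would amount to plain debromination. Anionic rearrangement of a benzyl ether and poor solubility of the lithium carboxylate at −78 °C are further hazards.
 - Fallback (cross-coupling and oxidative cleavage instead of organolithium chemistry; sets out from 15, returns at 17): Suzuki–Miyaura vinylation of 15 uses potassium vinyltrifluoroborate, Pd(OAc)2, SPhos and K2CO3 in dioxane/H2O at 90 °C, the bulky phosphine helping zerovalent palladium to insert into the hindered C–Br bond. It gives 2,4-bis(benzyloxy)-5,6-dimethyl-3-vinylbenzoic acid F5. Lemieux–Johnson cleavage of F5 (OsO4 cat., NaIO4, 2,6-lutidine, dioxane/H2O) then gives 17.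

**Further compounds**
F1 | step 3 | (E)-4-methylhex-4-en-3-one | CCC(=O)/C(C)=C/C
F2 | step 3 | dimethyl 2-(3-methyl-4-oxohexan-2-yl)malonate (mixture of diastereomers) | CCC(=O)C(C)C(C)C(C(=O)OC)C(=O)OC
F3 | step 3 | methyl 3,5,6-trimethyl-2,4-dioxocyclohexane-1-carboxylate (mixture of diastereomers and enol forms) | COC(=O)C1C(C)C(C)C(=O)C(C)C1=O
F4 | step 10 | 2,4-bis(benzyloxy)-3-formyl-5,6-dimethylbenzoic trifluoroacetic anhydride | O=C(OC(=O)C(F)(F)F)c1c(C)c(C)c(OCc2ccccc2)c(C=O)c1OCc1ccccc1
F5 | step 8 | 2,4-bis(benzyloxy)-5,6-dimethyl-3-vinylbenzoic acid | OC(=O)c1c(C)c(C)c(OCc2ccccc2)c(C=C)c1OCc1ccccc1
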